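**Retrosynthetic overview**
1. The last bond made is the C1–O ester, from ring alcohol 21 and silyl-protected (E)-ferulic acid 24. The core is an E,E-cyclodeca-3,7-diene: C1 ferulate carbinol, C2, C3(Me)=C4, C5, C6, C7(Me)=C8, C9 free carbinol, C10 isopropyl.
2. The strategy rests on the ring 1,5-diene C3=C4–C5–C6–C7=C8. Read as an oxy-Cope retron (break C5–C6, make a temporary C3–C8 bond), it folds the ten-membered ring onto the cyclohexane C3–C8–C9–C10–C1–C2, a trans-1-vinyl-2-isopropenylcyclohexanol that already carries C1, C9 and C10. The C3 methyl is traced to the enol triflate of the rearrangement enolate.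
3. The cyclohexane is opened at the same C3–C8 bond (retro carbonyl-ene) to an acyclic aldehyde. C10 and C1 come from an Evans syn-aldol, C9 from a hydroxyl-directed anti reduction of a C9 enone.
4. Ring order: temporary 1,3-dioxane (moves the PMB group from the primary to the C1 oxygen), then cyclohexane by ene closure, then ten-membered ring by four-carbon ring expansion, then the ferulate ester.

Key step: step 12

Remark: atom labels C1–C10 are those of the ten-membered ring of the target and are kept for the same atoms in every intermediate; the stereocentres made at C3 and C8 are temporary and are erased in step 12.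

**Step 1**
Reactants: 1 (R)-4-benzyl-3-(3-methylbutanoyl)oxazolidin-2-one; 2 3-(4-methoxybenzyloxy)propanal
Product: 4 (R)-4-benzyl-3-[(2R,3S)-3-hydroxy-5-(4-methoxybenzyloxy)-2-(propan-2-yl)pentanoyl]oxazolidin-2-one, via dibutylboron Z-enolate 3 (not isolated)
Conditions: Bu2BOTf, iPr2NEt, CH2Cl2, 0 °C; then 2, −78 → 0 °C; pH 7 buffer, MeOH, H2O2
Reagents that add atoms: none
Why: Evans boron syn-aldol, in which the Z-enolate reacts through a closed chair (Zimmerman–Traxler) transition state on the face away from the benzyl group of the (R)-auxiliary and so sets C10 (2R) and C1 (3S) in the syn relationship.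

**Step 2**
Reactants: 4 syn-aldol adduct
Product: 5 (2R,3S)-3-hydroxy-N-methoxy-5-(4-methoxybenzyloxy)-N-methyl-2-(propan-2-yl)pentanamide
Conditions: AlMe3, MeONHMe·HCl, CH2Cl2, −20 → 0 °C; aq. potassium sodium tartrate
Reagents that add atoms: N,O-dimethylhydroxylamine hydrochloride, CNOC.Cl
Why: Weinreb transamination of the N-acyloxazolidinone by the aluminium amide, assisted by the free C1 hydroxyl as its aluminium alkoxide so that the exocyclic carbonyl is attacked and the auxiliary is released without touching a stereocentre.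

**Step 3**
Reactants: 5 Weinreb amide; 6 2-methyl-1-propenylmagnesium bromide
Product: 7 (5R,6S)-6-hydroxy-8-(4-methoxybenzyloxy)-2-methyl-5-(propan-2-yl)oct-2-en-4-one
Conditions: 6 (3.5 equiv), THF, −20 → 0 °C; cold aq. NH4Cl
Reagents that add atoms: none
Why: Weinreb ketone synthesis, in which the chelated tetrahedral magnesium adduct formed after deprotonation of the hydroxyl survives until the quench, so that a single alkenyl group is added and the cold quench should keep C10 from epimerising.

**Step 4**
Reactants: 7 β-hydroxy enone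
Product: 8 (4S,5R,6S)-8-(4-methoxybenzyloxy)-2-methyl-5-(propan-2-yl)oct-2-ene-4,6-diol
Conditions: Me4NBH(OAc)3, MeCN/AcOH (1:1), −30 → −10 °C
Reagents that add atoms: none
Why: Evans–Saksena reduction, in which the C1 hydroxyl exchanges onto boron and delivers hydride intramolecularly to the C9 carbonyl through a chair transition state, giving the 1,3-anti diol (new C9 centre S) and only 1,2-reduction of the enone.

**Step 5**
Reactants: 8 anti-diol
Product: 9 (4S,5S)-5-[(2S,4S)-2-(4-methoxyphenyl)-1,3-dioxan-4-yl]-2,6-dimethylhept-2-en-4-ol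
Conditions: DDQ (1.2 equiv), 4 Å molecular sieves, CH2Cl2, 0 °C
Reagents that add atoms: none
Why: Anhydrous DDQ oxidative acetalisation of the PMB ether, in which the oxocarbenium ion formed by benzylic hydride abstraction is captured by the 1,3-related C1 hydroxyl as a six-membered acetal (the C9 hydroxyl would need an eight-membered ring) and the temporary acetal carbon settles with its aryl group equatorial and cis to the C4 substituent.

**Step 6**
Reactants: 9 acetal alcohol
Product: 10 tert-butyl{[(4S,5R)-5-[(2S,4S)-2-(4-methoxyphenyl)-1,3-dioxan-4-yl]-2,6-dimethylhept-2-en-4-yl]oxy}dimethylsilane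
Conditions: TBSOTf, 2,6-lutidine, CH2Cl2, −78 → 0 °C
Reagents that add atoms: tert-butyldimethylsilyl trifluoromethanesulfonate, CC(C)(C)[Si](C)(C)OS(=O)(=O)C(F)(F)F
Why: Silylation of the hindered secondary allylic C9 hydroxyl by the silyl triflate with a non-nucleophilic base, conditions under which the acetal and the alkene should be inert.

**Step 7**
Reactants: 10 silylated acetal
Product: 11 (3S,4R,5S)-5-(tert-butyldimethylsilyloxy)-3-(4-methoxybenzyloxy)-7-methyl-4-(propan-2-yl)oct-6-en-1-ol
Conditions: iBu2AlH (3 equiv), CH2Cl2, −78 → 0 °C; aq. potassium sodium tartrate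
Reagents that add atoms: none
Why: Regioselective reductive opening of the p-methoxybenzylidene acetal, in which the aluminium hydride binds the less hindered primary oxygen and cleaves that C–O bond, so that the PMB ether stays on the secondary C1 oxygen and the primary alcohol is freed.

**Step 8**
Reactants: 11 primary alcohol
Product: 12 (3S,4R,5S)-5-(tert-butyldimethylsilyloxy)-3-(4-methoxybenzyloxy)-7-methyl-4-(propan-2-yl)oct-6-enal
Conditions: Dess–Martin periodinane, NaHCO3, CH2Cl2, 0 °C → rt
Reagents that add atoms: none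
Why: Dess–Martin oxidation under buffered, non-basic conditions, which should give the β-alkoxy aldehyde without elimination of the C1 ether.

**Step 9**
Reactants: 12 aldehyde
Product: 13 (1R,2S,3R,4R,5S)-3-(tert-butyldimethylsilyloxy)-5-(4-methoxybenzyloxy)-4-(propan-2-yl)-2-(prop-1-en-2-yl)cyclohexan-1-ol
Conditions: Me2AlCl (1.1 equiv), CH2Cl2, −78 °C
Reagents that add atoms: none
Why: Lewis acid-promoted intramolecular carbonyl-ene reaction of the citronellal-to-isopulegol kind, which makes the temporary C3–C8 bond by 6-exo attack of the isobutenyl CH on the aluminium-bound aldehyde with transfer of a methyl hydrogen to oxygen; the chair that keeps the C1 ether, the C10 isopropyl group, the new isopropenyl group and the C3 oxygen equatorial and only the C9 silyl ether axial should set C8 cis to the C9 oxygen and the C3 hydroxyl trans to the isopropenyl group, and a single equivalent of Lewis acid keeps the aluminium monodentate so that it does not chelate the C1 ether.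

**Step 10**
Reactants: 13 cyclohexanol
Product: 14 (2R,3R,4R,5S)-3-(tert-butyldimethylsilyloxy)-5-(4-methoxybenzyloxy)-4-(propan-2-yl)-2-(prop-1-en-2-yl)cyclohexan-1-one
Conditions: Dess–Martin periodinane, NaHCO3, CH2Cl2, 0 °C; neutral work-up, used directly
Reagents that add atoms: none
Why: Buffered Dess–Martin oxidation of the secondary alcohol, which removes the temporary C3 stereocentre and should neither move the β,γ-alkene into conjugation nor epimerise C8.

**Step 11**
Reactants: 14 ketone; 15 vinylmagnesium bromide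
Product: 16 (1R,2R,3R,4R,5S)-1-ethenyl-3-(tert-butyldimethylsilyloxy)-5-(4-methoxybenzyloxy)-4-(propan-2-yl)-2-(prop-1-en-2-yl)cyclohexan-1-ol
Conditions: anhydrous CeCl3, THF, −78 °C; then 15, −78 °C; aq. NH4Cl
Reagents that add atoms: none
Why: Cerium-mediated 1,2-addition of the Grignard reagent, which suppresses enolisation of a ketone flanked by two β-oxygen groups, while the axial C9 silyl ether blocks the axial trajectory so that vinyl should enter equatorially, trans to the equatorial isopropenyl group, leaving the new C3 hydroxyl axial.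

**Step 12**
Reactants: 16 vinyl carbinol
Product: 19 (1Z,5E,7S,8R,9S)-7-(tert-butyldimethylsilyloxy)-9-(4-methoxybenzyloxy)-5-methyl-8-(propan-2-yl)cyclodeca-1,5-dien-1-yl trifluoromethanesulfonate, via potassium alkoxide 17 (not isolated), via potassium enolate 18 (not isolated)
Conditions: KH (1.3 equiv), 18-crown-6, THF, 0 °C → rt; then PhNTf2, −78 → 0 °C; aq. NH4Cl
Reagents that add atoms: N-phenylbis(trifluoromethanesulfonimide), O=S(=O)(N(c1ccccc1)S(=O)(=O)C(F)(F)F)C(F)(F)F
Why: Deprotonation gives the tertiary alkoxide 17, whose crown-separated oxyanion drives a concerted [3,3] sigmatropic shift in which the vinyl CH2 (C5) bonds to the isopropenyl CH2 (C6) while the temporary C3–C8 bond breaks, leaving the C7=C8 alkene and the C3=C4 enolate 18, which PhNTf2 then sulfonylates on oxygen. The closest known reaction type is the anionic oxy-Cope ring expansion of trans-1-vinyl-2-isopropenylcyclohexanols to (E)-cyclodec-5-enone enolates, combined with electrophilic trapping of the regiodefined enolate. The ten-membered ring is closed not end to end but by four-carbon ring expansion of the cyclohexane, the new C5–C6 bond forming across a chair six-centre transition state. No new stereocentre is made: C3 and C8 become sp2, C1, C9 and C10 are spectators, and the geometry of both new ring alkenes follows from that chair, in which the ring bonds C3–C2 and C8–C9 are pseudo-equatorial so that C2 ends trans to C5 and C9 trans to C6. The step needs trans geometry at both alkenes and a single enolate regioisomer; the first is secured by the trans-diequatorial vinyl and isopropenyl groups held by the axial C9 silyl ether, the second because the rearrangement delivers the enolate only toward C4 and it is triflated at −78 °C before proton transfer could move it toward C2 and expel the C1 ether. A silyl shift from the C9 oxygen to the syn-axial C3 alkoxide would be reversible and should not divert material, since only the tertiary alkoxide rearranges.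

**Step 13**
Reactants: 19 enol triflate
Product: 20 (1S,2R,3S,4E,8E)-3-(tert-butyldimethylsilyloxy)-1-(4-methoxybenzyloxy)-5,9-dimethyl-2-(propan-2-yl)cyclodeca-4,8-diene
Conditions: Fe(acac)3 (10 mol %), MeMgBr, THF/NMP, −30 → 0 °C
Reagents that add atoms: methylmagnesium bromide, C[Mg]Br
Why: Iron-catalysed Kumada-type cross-coupling of an alkenyl triflate with a methyl Grignard reagent, which replaces C–OTf by C–CH3 with retention of alkene geometry and so keeps the trans ring alkene C3=C4.

**Step 14**
Reactants: 20 PMB ether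
Product: 21 (1S,2R,3S,4E,8E)-3-(tert-butyldimethylsilyloxy)-5,9-dimethyl-2-(propan-2-yl)cyclodeca-4,8-dien-1-ol
Conditions: DDQ (1.3 equiv), CH2Cl2/pH 7 phosphate buffer (10:1), 0 °C
Reagents that add atoms: none
Why: Oxidative PMB cleavage by DDQ (benzylic hydride abstraction, then hydrolysis of the oxocarbenium ion) in a buffered two-phase medium that should spare the silyl ether and keep acid away from the 1,5-diene, which is prone to transannular cyclisation.

**Step 15**
Reactants: 22 (E)-ferulic acid
Product: 24 (2E)-3-[4-(tert-butyldimethylsilyloxy)-3-methoxyphenyl]prop-2-enoic acid, via bis-TBS ferulate 23 (not isolated)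
Conditions: TBSCl (2.5 equiv), imidazole, DMF, rt; then AcOH/THF/H2O, rt
Reagents that add atoms: tert-butyldimethylsilyl chloride, CC(C)(C)[Si](C)(C)Cl
Why: Exhaustive silylation followed by selective hydrolysis of the far more labile silyl ester, which should leave the phenol protected and the acid free.

**Step 16**
Reactants: 21 ring alcohol; 24 4-O-TBS-ferulic acid
Product: 25 (1S,2R,3S,4E,8E)-3-(tert-butyldimethylsilyloxy)-5,9-dimethyl-2-(propan-2-yl)cyclodeca-4,8-dien-1-yl (2E)-3-[4-(tert-butyldimethylsilyloxy)-3-methoxyphenyl]prop-2-enoate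
Conditions: DCC, DMAP, CH2Cl2, 0 °C → rt
Reagents that add atoms: none
Why: Steglich esterification, in which DMAP turns the O-acylisourea into an acylpyridinium ion that acylates the hindered C1 hydroxyl with retention at C1 while the phenol and the C9 hydroxyl are masked as silyl ethers.

**Step 17**
Reactants: 25 bis-silyl ester
Product: 26 (1S,2S,3S,4E,8E)-3-hydroxy-5,9-dimethyl-2-(propan-2-yl)cyclodeca-4,8-dien-1-yl (2E)-3-(4-hydroxy-3-methoxyphenyl)prop-2-enoate (CNP0378519.1)
Conditions: HF·pyridine, pyridine, THF, 0 °C → rt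
Reagents that add atoms: none
Why: Fluoride-mediated cleavage of both silyl ethers under pyridine-buffered, weakly acidic conditions, which should avoid base-induced acyl migration from the C1 to the C9 oxygen and stay too mild for transannular cyclisation of the 1,5-diene.

**Compound list**
1 | (R)-4-benzyl-3-(3-methylbutanoyl)oxazolidin-2-one | CC(C)CC(=O)N1[C@H](Cc2ccccc2)COC1=O | starting material
2 | 3-(4-methoxybenzyloxy)propanal | COc1ccc(COCCC=O)cc1 | starting material
3 | dibutylboron (Z)-enolate of 1 | CC(C)/C=C(\OB(CCCC)CCCC)N1[C@H](Cc2ccccc2)COC1=O | intermediate (not isolated)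
4 | (R)-4-benzyl-3-[(2R,3S)-3-hydroxy-5-(4-methoxybenzyloxy)-2-(propan-2-yl)pentanoyl]oxazolidin-2-one | COc1ccc(COCC[C@H](O)[C@@H](C(C)C)C(=O)N2[C@H](Cc3ccccc3)COC2=O)cc1 | intermediate
5 | (2R,3S)-3-hydroxy-N-methoxy-5-(4-methoxybenzyloxy)-N-methyl-2-(propan-2-yl)pentanamide | COc1ccc(COCC[C@H](O)[C@@H](C(C)C)C(=O)N(C)OC)cc1 | intermediate
6 | 2-methyl-1-propenylmagnesium bromide | CC(C)=C[Mg]Br | starting material
7 | (5R,6S)-6-hydroxy-8-(4-methoxybenzyloxy)-2-methyl-5-(propan-2-yl)oct-2-en-4-one | COc1ccc(COCC[C@H](O)[C@@H](C(C)C)C(=O)C=C(C)C)cc1 | intermediate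
8 | (4S,5R,6S)-8-(4-methoxybenzyloxy)-2-methyl-5-(propan-2-yl)oct-2-ene-4,6-diol | COc1ccc(COCC[C@H](O)[C@@H](C(C)C)[C@@H](O)C=C(C)C)cc1 | intermediate
9 | (4S,5S)-5-[(2S,4S)-2-(4-methoxyphenyl)-1,3-dioxan-4-yl]-2,6-dimethylhept-2-en-4-ol | COc1ccc([C@H]2OCC[C@H](O2)[C@@H](C(C)C)[C@@H](O)C=C(C)C)cc1 | intermediate
10 | tert-butyl{[(4S,5R)-5-[(2S,4S)-2-(4-methoxyphenyl)-1,3-dioxan-4-yl]-2,6-dimethylhept-2-en-4-yl]oxy}dimethylsilane | COc1ccc([C@H]2OCC[C@H](O2)[C@@H](C(C)C)[C@@H](O[Si](C)(C)C(C)(C)C)C=C(C)C)cc1 | intermediate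
11 | (3S,4R,5S)-5-(tert-butyldimethylsilyloxy)-3-(4-methoxybenzyloxy)-7-methyl-4-(propan-2-yl)oct-6-en-1-ol | OCC[C@H](OCc1ccc(OC)cc1)[C@@H](C(C)C)[C@@H](O[Si](C)(C)C(C)(C)C)C=C(C)C | intermediate
12 | (3S,4R,5S)-5-(tert-butyldimethylsilyloxy)-3-(4-methoxybenzyloxy)-7-methyl-4-(propan-2-yl)oct-6-enal | O=CC[C@H](OCc1ccc(OC)cc1)[C@@H](C(C)C)[C@@H](O[Si](C)(C)C(C)(C)C)C=C(C)C | intermediate
13 | (1R,2S,3R,4R,5S)-3-(tert-butyldimethylsilyloxy)-5-(4-methoxybenzyloxy)-4-(propan-2-yl)-2-(prop-1-en-2-yl)cyclohexan-1-ol | O[C@H]1[C@H](C(C)=C)[C@H](O[Si](C)(C)C(C)(C)C)[C@H](C(C)C)[C@@H](OCc2ccc(OC)cc2)C1 | intermediate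
14 | (2R,3R,4R,5S)-3-(tert-butyldimethylsilyloxy)-5-(4-methoxybenzyloxy)-4-(propan-2-yl)-2-(prop-1-en-2-yl)cyclohexan-1-one | O=C1[C@H](C(C)=C)[C@H](O[Si](C)(C)C(C)(C)C)[C@H](C(C)C)[C@@H](OCc2ccc(OC)cc2)C1 | intermediate
15 | vinylmagnesium bromide | C=C[Mg]Br | starting material
16 | (1R,2R,3R,4R,5S)-1-ethenyl-3-(tert-butyldimethylsilyloxy)-5-(4-methoxybenzyloxy)-4-(propan-2-yl)-2-(prop-1-en-2-yl)cyclohexan-1-ol | C=C[C@@]1(O)[C@H](C(C)=C)[C@H](O[Si](C)(C)C(C)(C)C)[C@H](C(C)C)[C@@H](OCc2ccc(OC)cc2)C1 | intermediate
17 | potassium alkoxide of 16 | C=C[C@@]1([O-])[C@H](C(C)=C)[C@H](O[Si](C)(C)C(C)(C)C)[C@H](C(C)C)[C@@H](OCc2ccc(OC)cc2)C1.[K+] | intermediate (not isolated)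
18 | potassium cyclodeca-1,5-dien-1-olate (C3=C4 enolate, both ring alkenes trans) | COc1ccc(CO[C@H]2C/C([O-])=C/CC/C(C)=C/[C@H](O[Si](C)(C)C(C)(C)C)[C@@H]2C(C)C)cc1.[K+] | intermediate (not isolated)
19 | (1Z,5E,7S,8R,9S)-7-(tert-butyldimethylsilyloxy)-9-(4-methoxybenzyloxy)-5-methyl-8-(propan-2-yl)cyclodeca-1,5-dien-1-yl trifluoromethanesulfonate | COc1ccc(CO[C@H]2C/C(OS(=O)(=O)C(F)(F)F)=C/CC/C(C)=C/[C@H](O[Si](C)(C)C(C)(C)C)[C@@H]2C(C)C)cc1 | intermediate
20 | (1S,2R,3S,4E,8E)-3-(tert-butyldimethylsilyloxy)-1-(4-methoxybenzyloxy)-5,9-dimethyl-2-(propan-2-yl)cyclodeca-4,8-diene | COc1ccc(CO[C@H]2C/C(C)=C/CC/C(C)=C/[C@H](O[Si](C)(C)C(C)(C)C)[C@@H]2C(C)C)cc1 | intermediate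
21 | (1S,2R,3S,4E,8E)-3-(tert-butyldimethylsilyloxy)-5,9-dimethyl-2-(propan-2-yl)cyclodeca-4,8-dien-1-ol | O[C@H]1C/C(C)=C/CC/C(C)=C/[C@H](O[Si](C)(C)C(C)(C)C)[C@@H]1C(C)C | intermediate
22 | (E)-ferulic acid | COc1cc(/C=C/C(=O)O)ccc1O | starting material
23 | tert-butyldimethylsilyl (2E)-3-[4-(tert-butyldimethylsilyloxy)-3-methoxyphenyl]prop-2-enoate | COc1cc(/C=C/C(=O)O[Si](C)(C)C(C)(C)C)ccc1O[Si](C)(C)C(C)(C)C | intermediate (not isolated)
24 | (2E)-3-[4-(tert-butyldimethylsilyloxy)-3-methoxyphenyl]prop-2-enoic acid | COc1cc(/C=C/C(=O)O)ccc1O[Si](C)(C)C(C)(C)C | intermediate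
25 | (1S,2R,3S,4E,8E)-3-(tert-butyldimethylsilyloxy)-5,9-dimethyl-2-(propan-2-yl)cyclodeca-4,8-dien-1-yl (2E)-3-[4-(tert-butyldimethylsilyloxy)-3-methoxyphenyl]prop-2-enoate | COc1cc(/C=C/C(=O)O[C@H]2C/C(C)=C/CC/C(C)=C/[C@H](O[Si](C)(C)C(C)(C)C)[C@@H]2C(C)C)ccc1O[Si](C)(C)C(C)(C)C | intermediate
26 | (1S,2S,3S,4E,8E)-3-hydroxy-5,9-dimethyl-2-(propan-2-yl)cyclodeca-4,8-dien-1-yl (2E)-3-(4-hydroxy-3-methoxyphenyl)prop-2-enoate | COc1cc(/C=C/C(=O)O[C@H]2C/C(C)=C/CC/C(C)=C/[C@H](O)[C@@H]2C(C)C)ccc1O | target

**Count**
Total steps: 17. Longest linear sequence: 16 steps (steps 1–14, 16 and 17); step 15 is a one-step side branch.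

**Steps most likely to fail**

1. Step 9 (ene closure). The closure may select the other chair. With the C9 silyl ether axial, its C–O bond lies close to the alkene plane and suffers allylic strain against the cis methyl of the isobutenyl group. Relief of that strain, or chelation of the C1 ether, would put the isopropyl group and the C1 ether axial and invert C8 relative to C9. The C8-epimeric ketone has no reliable steric bias for the vinyl addition. Ionisation of the allylic silyl ether by the Lewis acid is a second possible loss. Fallback: from aldehyde 12 the closure is run under deliberate chelate control (Me2AlCl, 2.5 equiv, CH2Cl2, −78 °C). A cationic aluminium centre then bridges the aldehyde and the C1 ether oxygen and holds both axial, with the C9 silyl ether equatorial and free of allylic strain. This should give the C8-epimeric cyclohexanol F1. Buffered Dess–Martin oxidation gives the ketone F2. Vinylmagnesium bromide, added after precomplexation with MgBr2·OEt2 in CH2Cl2/Et2O, should react under chelation by the same C1 ether from the face away from that axial ether, to give the vinyl carbinol F3 with vinyl again trans to isopropenyl. F3 is the C3,C8-bis-epimer of 16. Because both centres become sp2 in the rearrangement, its potassium alkoxide (KH, 18-crown-6, then PhNTf2) should pass through the corresponding chair and rejoin the route at enol triflate 19.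

2. Step 12 (ring expansion and triflation). The enolate may be sulfonylated slowly or incompletely. Proton transfer could then move it toward C2, with loss of the C1 ether by β-elimination, or it could be protonated to the ketone on work-up. The silyl shift to the C3 alkoxide may also slow the rearrangement. Fallback: from carbinol 16 the same rearrangement is run, but enolate 18 is captured at −78 °C with ClP(O)(OEt)2, a hard electrophile that reacts on oxygen only, to give the diethyl enol phosphate F4. Coupling of F4 with Me3Al catalysed by Pd(PPh3)4 (ClCH2CH2Cl, rt) installs the C3 methyl with retention and rejoins the route at diene 20.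

3. Step 11 (vinyl addition). Competing enolisation of the ketone by the basic organometallic would lead to β-elimination of the C9 silyloxy or C1 ether group, to conjugation of the isopropenyl alkene, or to recovered ketone. Fallback: from ketone 14, the less basic and smaller ethynylmagnesium bromide (THF, −78 → 0 °C) is added; the axial C9 silyl ether still forces equatorial entry, giving the ethynyl carbinol F5. Semihydrogenation (H2, Pd/CaCO3 poisoned with Pb(OAc)2, quinoline, EtOAc) then gives carbinol 16.

**Further compounds**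
F1 | step 9 | (1R,2R,3R,4R,5S)-3-(tert-butyldimethylsilyloxy)-5-(4-methoxybenzyloxy)-4-(propan-2-yl)-2-(prop-1-en-2-yl)cyclohexan-1-ol (C8 epimer of 13) | O[C@H]1[C@@H](C(C)=C)[C@H](O[Si](C)(C)C(C)(C)C)[C@H](C(C)C)[C@@H](OCc2ccc(OC)cc2)C1
F2 | step 9 | (2S,3R,4R,5S)-3-(tert-butyldimethylsilyloxy)-5-(4-methoxybenzyloxy)-4-(propan-2-yl)-2-(prop-1-en-2-yl)cyclohexan-1-one (C8 epimer of 14) | O=C1[C@@H](C(C)=C)[C@H](O[Si](C)(C)C(C)(C)C)[C@H](C(C)C)[C@@H](OCc2ccc(OC)cc2)C1
F3 | step 9 | (1S,2S,3R,4R,5S)-1-ethenyl-3-(tert-butyldimethylsilyloxy)-5-(4-methoxybenzyloxy)-4-(propan-2-yl)-2-(prop-1-en-2-yl)cyclohexan-1-ol (C3,C8-bis-epimer of 16) | C=C[C@]1(O)[C@@H](C(C)=C)[C@H](O[Si](C)(C)C(C)(C)C)[C@H](C(C)C)[C@@H](OCc2ccc(OC)cc2)C1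
F4 | step 12 | (1Z,5E,7S,8R,9S)-7-(tert-butyldimethylsilyloxy)-9-(4-methoxybenzyloxy)-5-methyl-8-(propan-2-yl)cyclodeca-1,5-dien-1-yl diethyl phosphate | COc1ccc(CO[C@H]2C/C(OP(=O)(OCC)OCC)=C/CC/C(C)=C/[C@H](O[Si](C)(C)C(C)(C)C)[C@@H]2C(C)C)cc1
F5 | step 11 | (1S,2R,3R,4R,5S)-1-ethynyl-3-(tert-butyldimethylsilyloxy)-5-(4-methoxybenzyloxy)-4-(propan-2-yl)-2-(prop-1-en-2-yl)cyclohexan-1-ol (ethynyl analogue of 16) | C#C[C@@]1(O)[C@H](C(C)=C)[C@H](O[Si](C)(C)C(C)(C)C)[C@H](C(C)C)[C@@H](OCc2ccc(OC)cc2)C1
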